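**Plan**

- Target numbering: ring C1 (C=O), C2=C3, C4H2, C5 (carbinol, S), C6H2; side chain C1'H2–C2'(=O)–C3'…C19'.
- Cuts, in retrosynthetic order: C2'–C3' (ketone–alkyl bond of the side chain), the C2=C3 unsaturation, then C5–C6.
- The ring carries a β-ketol, C1(=O)–C6H2–C5(OH), which is an intramolecular aldol retron; cutting C5–C6 opens the carbocycle to the open-chain 8,8-dimethoxyoctane-2,6-dione.
- Forward: the diketone is assembled by Weinreb ketone synthesis and Wacker oxidation, and the six-membered ring closes in the aldol step. Silylation, regioselective dehydrogenation and acetal-to-acid conversion follow, and the C17 chain is joined last by Negishi acylation before desilylation.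
- Stereochemistry: C5, the only stereocentre, is set by (S)-proline in the ring-closing aldol addition; both Z alkenes come unchanged from linoleic acid.

Key step: step 4

Remark: the sense of induction in step 4 is assigned by analogy with the Hajos–Parrish cyclisation; should (S)-proline favour the R ketol, (R)-proline is used and nothing else changes.
Remark: the spatial arrangement at the carbinol carbon is the same from 6 to 18; the descriptor reads R in 8, 11 and 15 only because the CIP priorities of the neighbours change.

**Step 1**
Reactants: 1 methyl 3,3-dimethoxypropanoate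
Product: 2 N,3,3-trimethoxy-N-methylpropanamide
Conditions: MeNH(OMe)·HCl, iPrMgCl, THF, −20 °C
Reagents that add atoms: N,O-dimethylhydroxylamine hydrochloride, CNOC.Cl
Why: Aminolysis of the ester by the chloromagnesium amide of N,O-dimethylhydroxylamine (Weinreb amide formation) is fast at −20 °C, and this weakly basic amide should leave the β,β-dimethoxy group in place.

**Step 2**
Reactants: 2 N,3,3-trimethoxy-N-methylpropanamide; 3 pent-4-en-1-ylmagnesium bromide (commercial THF solution)
Product: 4 1,1-dimethoxyoct-7-en-3-one
Conditions: THF, −78 to 0 °C; cold sat. aq NH4Cl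
Reagents that add atoms: none
Why: Weinreb ketone synthesis: the Grignard reagent adds once to give a magnesium-chelated tetrahedral adduct that collapses to the ketone only on quenching, so no tertiary alcohol forms and the β-keto acetal never meets base.

**Step 3**
Reactants: 4 1,1-dimethoxyoct-7-en-3-one
Product: 5 8,8-dimethoxyoctane-2,6-dione
Conditions: PdCl2 (10 mol %), CuCl (1 equiv), O2 (1 atm), DMF–H2O (7:1), rt
Reagents that add atoms: water, O
Why: Tsuji–Wacker oxidation: Markovnikov hydroxypalladation of the terminal alkene and β-hydride elimination give the methyl ketone, CuCl and O2 re-oxidise palladium, and the weakly acidic DMF–water medium should spare the dimethyl acetal.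

**Step 4**
Reactants: 5 8,8-dimethoxyoctane-2,6-dione
Product: 6 (3S)-3-(2,2-dimethoxyethyl)-3-hydroxycyclohexan-1-one
Conditions: (S)-proline (30 mol %), DMF, 15 °C, stopped at the ketol stage; pH 7 phosphate buffer, EtOAc
Reagents that add atoms: none
Why: Proposed new method: (S)-proline condenses with the less hindered methyl ketone of 5 to give the terminal enamine, whose CH2 carbon adds to the C6 ketone through a chair-like six-membered transition state in which the carboxylic acid hydrogen-bonds to the acceptor oxygen, and hydrolysis of the iminium ion releases ketol 6 and the catalyst. The closest known reaction type is the proline-mediated intramolecular aldol addition of the Hajos–Parrish kind and its extension to heptane-2,6-diones, which has not been shown to give a lone tertiary carbinol from an unactivated open-chain dialkyl ketone in high enantiomeric purity. The six-membered ring closes in the 6-(enolendo)-exo-trig mode, the enamine double bond lying inside the forming ring and the acceptor C=O outside it. The new stereocentre (C5 of the target) is controlled by the catalyst, because the acid-to-carbonyl hydrogen bond fixes where the acceptor oxygen sits in the chair and the CH2CH(OMe)2 arm must take the other position, which by analogy with the Hajos–Parrish ketol is expected to give the S carbinol. Regioselectivity between the two possible six-ring closures is needed and is secured by the substrate, since the other closure requires the internal, more hindered enamine at C7 of the ketone that carries the acetal arm, while C3 and C5 enamines could only form four-membered rings. The reaction must also stop at the ketol, which the secondary amino acid at 15 °C without added strong acid and a neutral work-up should allow, and the acetal keeps the acceptor from being an enolised 1,3-dicarbonyl.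

**Step 5**
Reactants: 6 (3S)-3-(2,2-dimethoxyethyl)-3-hydroxycyclohexan-1-one
Product: 7 (3S)-3-(2,2-dimethoxyethyl)-3-(triethylsilyloxy)cyclohexan-1-one
Conditions: Et3SiCl, imidazole, 4-(dimethylamino)pyridine (cat.), DMF, rt to 40 °C
Reagents that add atoms: chlorotriethylsilane, CC[Si](Cl)(CC)CC
Why: Silylation of the tertiary alcohol by the silyl chloride under imidazole and nucleophilic catalysis avoids a silyl triflate, which would ionise the dimethyl acetal, and the resulting ether blocks alkoxide-driven retro-aldol cleavage and dehydration in the steps that follow.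

**Step 6**
Reactants: 7 (3S)-3-(2,2-dimethoxyethyl)-3-(triethylsilyloxy)cyclohexan-1-one
Product: 8 {[(5R)-5-(2,2-dimethoxyethyl)-5-(triethylsilyloxy)cyclohex-1-en-1-yl]oxy}trimethylsilane
Conditions: LiN(iPr)2, Me3SiCl (internal quench), THF, −78 °C; Et3N, pentane, cold aq NaHCO3
Reagents that add atoms: chlorotrimethylsilane, C[Si](C)(C)Cl
Why: Kinetic enolisation with the hindered amide base takes the unhindered C6 proton and not the neopentyl C2 proton beside the silyloxy carbon, and in situ O-silylation traps that enolate before it can equilibrate or expel silanolate.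

**Step 7**
Reactants: 8 {[(5R)-5-(2,2-dimethoxyethyl)-5-(triethylsilyloxy)cyclohex-1-en-1-yl]oxy}trimethylsilane
Product: 9 (5S)-5-(2,2-dimethoxyethyl)-5-(triethylsilyloxy)cyclohex-2-en-1-one
Conditions: Pd(OAc)2 (1.05 equiv), MeCN, rt
Reagents that add atoms: none
Why: Saegusa–Ito oxidation: the silyl enol ether is converted to a palladium enolate that undergoes β-hydride elimination, placing the double bond between the former C5 and C6 of the cyclohexanone, on the side away from the quaternary carbinol carbon, whose configuration is not touched.

**Step 8**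
Reactants: 9 (5S)-5-(2,2-dimethoxyethyl)-5-(triethylsilyloxy)cyclohex-2-en-1-one
Product: 10 2-[(1S)-5-oxo-1-(triethylsilyloxy)cyclohex-3-en-1-yl]acetaldehyde
Conditions: pyridinium p-toluenesulfonate (0.2 equiv), acetone–H2O (10:1), rt
Reagents that add atoms: water, O
Why: Acid-catalysed acetal hydrolysis (transacetalisation to acetone) removes the acyclic dimethyl acetal under conditions too mild to cleave a hindered tertiary triethylsilyl ether or to eliminate the β-silyloxy group.

**Step 9**
Reactants: 10 2-[(1S)-5-oxo-1-(triethylsilyloxy)cyclohex-3-en-1-yl]acetaldehyde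
Product: 11 2-[(1R)-5-oxo-1-(triethylsilyloxy)cyclohex-3-en-1-yl]acetic acid
Conditions: NaClO2, NaH2PO4, 2-methylbut-2-ene, t-BuOH–H2O, 0 °C
Reagents that add atoms: sodium chlorite, [Na+].[O-]Cl=O
Why: Pinnick oxidation: chlorous acid at about pH 4 oxidises the aldehyde to the acid and touches neither the enone nor the silyl ether, while 2-methylbut-2-ene removes the hypochlorous acid formed.

**Step 10**
Reactants: 12 linoleic acid
Product: 14 (8Z,11Z)-1-iodoheptadeca-8,11-diene, via Barton ester 13 (not isolated)
Conditions: N-hydroxypyridine-2-thione, DCC, 4-(dimethylamino)pyridine (cat.), CH2Cl2, rt, dark; then CHI3, cyclohexene, tungsten lamp, rt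
Reagents that add atoms: iodoform, IC(I)I
Why: Barton decarboxylative iodination: the O-acyl thiohydroxamate fragments under visible light to CO2 and the primary alkyl radical, which abstracts iodine from iodoform far faster than it can abstract a bis-allylic hydrogen, so the skipped Z,Z-diene should pass unchanged.

**Step 11**
Reactants: 11 2-[(1R)-5-oxo-1-(triethylsilyloxy)cyclohex-3-en-1-yl]acetic acid; 14 (8Z,11Z)-1-iodoheptadeca-8,11-diene
Product: 17 (5S)-5-[(10Z,13Z)-2-oxononadeca-10,13-dien-1-yl]-5-(triethylsilyloxy)cyclohex-2-en-1-one, via acid chloride 15 (not isolated), via alkylzinc iodide 16 (not isolated)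
Conditions: 11, 1-chloro-N,N,2-trimethylprop-1-en-1-amine, CH2Cl2, 0 °C; 14, Zn dust (Me3SiCl/1,2-dibromoethane-activated), THF, 40 °C; combined, Pd(PPh3)4 (5 mol %), THF, 0 °C to rt
Reagents that add atoms: none
Why: Negishi acylation: the acid chloride, made under neutral conditions, adds oxidatively to zerovalent palladium, the alkylzinc iodide transmetalates and reductive elimination forms the C2'–C3' bond, while the organozinc is too mild to add to the enone or to the new ketone.

**Step 12**
Reactants: 17 (5S)-5-[(10Z,13Z)-2-oxononadeca-10,13-dien-1-yl]-5-(triethylsilyloxy)cyclohex-2-en-1-one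
Product: 18 (5S)-5-hydroxy-5-[(10Z,13Z)-2-oxononadeca-10,13-dien-1-yl]cyclohex-2-en-1-one
Conditions: HF·pyridine, pyridine, THF, 0 °C; Me3SiOMe quench
Reagents that add atoms: none
Why: Fluoride-mediated desilylation in pyridine-buffered medium cleaves the Si–O bond without base, so the doubly β-keto tertiary alcohol is freed without retro-aldol cleavage or dehydration and C5 keeps its S configuration.

**Compound list**

1 | methyl 3,3-dimethoxypropanoate | COC(=O)CC(OC)OC | starting material
2 | N,3,3-trimethoxy-N-methylpropanamide | CON(C)C(=O)CC(OC)OC | intermediate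
3 | pent-4-en-1-ylmagnesium bromide | C=CCCC[Mg]Br | starting material
4 | 1,1-dimethoxyoct-7-en-3-one | C=CCCCC(=O)CC(OC)OC | intermediate
5 | 8,8-dimethoxyoctane-2,6-dione | CC(=O)CCCC(=O)CC(OC)OC | intermediate
6 | (3S)-3-(2,2-dimethoxyethyl)-3-hydroxycyclohexan-1-one | COC(OC)C[C@@]1(O)CCCC(=O)C1 | intermediate
7 | (3S)-3-(2,2-dimethoxyethyl)-3-(triethylsilyloxy)cyclohexan-1-one | COC(OC)C[C@@]1(O[Si](CC)(CC)CC)CCCC(=O)C1 | intermediate
8 | {[(5R)-5-(2,2-dimethoxyethyl)-5-(triethylsilyloxy)cyclohex-1-en-1-yl]oxy}trimethylsilane | COC(OC)C[C@@]1(O[Si](CC)(CC)CC)CCC=C(O[Si](C)(C)C)C1 | intermediate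
9 | (5S)-5-(2,2-dimethoxyethyl)-5-(triethylsilyloxy)cyclohex-2-en-1-one | COC(OC)C[C@@]1(O[Si](CC)(CC)CC)CC=CC(=O)C1 | intermediate
10 | 2-[(1S)-5-oxo-1-(triethylsilyloxy)cyclohex-3-en-1-yl]acetaldehyde | O=CC[C@@]1(O[Si](CC)(CC)CC)CC=CC(=O)C1 | intermediate
11 | 2-[(1R)-5-oxo-1-(triethylsilyloxy)cyclohex-3-en-1-yl]acetic acid | OC(=O)C[C@@]1(O[Si](CC)(CC)CC)CC=CC(=O)C1 | intermediate
12 | linoleic acid, (9Z,12Z)-octadeca-9,12-dienoic acid | CCCCC/C=C\C/C=C\CCCCCCCC(=O)O | starting material
13 | 2-thioxopyridin-1(2H)-yl (9Z,12Z)-octadeca-9,12-dienoate (Barton ester) | CCCCC/C=C\C/C=C\CCCCCCCC(=O)On1ccccc1=S | intermediate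
14 | (8Z,11Z)-1-iodoheptadeca-8,11-diene | CCCCC/C=C\C/C=C\CCCCCCCI | intermediate
15 | 2-[(1R)-5-oxo-1-(triethylsilyloxy)cyclohex-3-en-1-yl]acetyl chloride | ClC(=O)C[C@@]1(O[Si](CC)(CC)CC)CC=CC(=O)C1 | intermediate
16 | [(8Z,11Z)-heptadeca-8,11-dien-1-yl]zinc iodide | CCCCC/C=C\C/C=C\CCCCCCC[Zn]I | intermediate
17 | (5S)-5-[(10Z,13Z)-2-oxononadeca-10,13-dien-1-yl]-5-(triethylsilyloxy)cyclohex-2-en-1-one | CCCCC/C=C\C/C=C\CCCCCCCC(=O)C[C@@]1(O[Si](CC)(CC)CC)CC=CC(=O)C1 | intermediate
18 | (5S)-5-hydroxy-5-[(10Z,13Z)-2-oxononadeca-10,13-dien-1-yl]cyclohex-2-en-1-one (CNP0252404.1) | CCCCC/C=C\C/C=C\CCCCCCCC(=O)C[C@@]1(O)CC=CC(=O)C1 | target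

**Step count**

Total steps: 12. Longest linear sequence: 11 steps (steps 1 to 9, 11 and 12, from methyl 3,3-dimethoxypropanoate); step 10 is the side branch.

**Steps most likely to fail**

Step 4. The catalyst may discriminate poorly between the two faces of the dialkyl ketone. The ketol may also dehydrate, or the β-keto acetal may lose methanol through an enamine on the acceptor side. The fallback uses known chemistry and sets out from 5. Pyrrolidine and acetic acid in toluene should cyclise and dehydrate 5 on purpose to the achiral 3-(2,2-dimethoxyethyl)cyclohex-2-en-1-one F1. Copper-catalysed enantioselective conjugate borylation then sets the tertiary centre: bis(pinacolato)diboron, [Cu(MeCN)4]PF6, the QuinoxP* enantiomer that places boron on the required face, LiOtBu, DMSO. This should give (3R)-3-(2,2-dimethoxyethyl)-3-(4,4,5,5-tetramethyl-1,3,2-dioxaborolan-2-yl)cyclohexan-1-one F2. Oxidation of the C–B bond with retention (NaBO3·4H2O, THF–H2O) returns to the route at 6.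

Step 11. The β-silyloxy acid chloride may lose HCl or silanol before it couples, or transmetalation may be too slow to outrun decarbonylation of the acylpalladium species. The fallback sets out from aldehyde 10 and iodide 14. CrCl2 with catalytic cobalt phthalocyanine, Co(C32H16N8), in DMF should turn 14 into an alkylchromium reagent that adds to aldehydes and leaves ketones and enones alone. This should give (5S)-5-[(10Z,13Z)-2-hydroxynonadeca-10,13-dien-1-yl]-5-(triethylsilyloxy)cyclohex-2-en-1-one F3 as a mixture of carbinol epimers. Oxidation with Dess–Martin periodinane buffered with NaHCO3 in CH2Cl2 returns to the route at 17.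

Step 3. The β-keto acetal may hydrolyse or lose methanol in the acidic copper chloride medium, and the double bond may migrate before it is oxidised. The fallback sets out from 2 and carries the methyl ketone in masked form through the Grignard step. Commercial 2-(3-chloropropyl)-2-methyl-1,3-dioxolane and Mg in THF give [3-(2-methyl-1,3-dioxolan-2-yl)propyl]magnesium chloride F4. Its addition to 2 should give 1,1-dimethoxy-6-(2-methyl-1,3-dioxolan-2-yl)hexan-3-one F5. Pyridinium p-toluenesulfonate in wet acetone at rt should then remove the ketone-derived dioxolane much faster than the aldehyde-derived acetal, which the neighbouring carbonyl deactivates, and this returns to the route at 5.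

**Further compounds**

F1 | step 4 | 3-(2,2-dimethoxyethyl)cyclohex-2-en-1-one | COC(OC)CC1=CC(=O)CCC1
F2 | step 4 | (3R)-3-(2,2-dimethoxyethyl)-3-(4,4,5,5-tetramethyl-1,3,2-dioxaborolan-2-yl)cyclohexan-1-one | COC(OC)C[C@@]1(B2OC(C)(C)C(C)(C)O2)CCCC(=O)C1
F3 | step 11 | (5S)-5-[(10Z,13Z)-2-hydroxynonadeca-10,13-dien-1-yl]-5-(triethylsilyloxy)cyclohex-2-en-1-one, both carbinol epimers | CCCCC/C=C\C/C=C\CCCCCCCC(O)C[C@@]1(O[Si](CC)(CC)CC)CC=CC(=O)C1
F4 | step 3 | [3-(2-methyl-1,3-dioxolan-2-yl)propyl]magnesium chloride | CC1(CCC[Mg]Cl)OCCO1
F5 | step 3 | 1,1-dimethoxy-6-(2-methyl-1,3-dioxolan-2-yl)hexan-3-one | COC(OC)CC(=O)CCCC1(C)OCCO1
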